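The synthesis rests on cutting C2–C3 of the upper pyran (C) ring. C2 carries both O1 and the pyrogallol B ring, so it is read as the carbonyl carbon of an aryl gallate. C3 is read as the internal alkene carbon of an allyl group ortho to that ester on the A ring. A titanium-alkylidene olefinic ester cyclization converts this open, achiral, depside-like ester into the flav-2-ene in one operation. Reagent-controlled hydroboration then sets C2 and C3 across the new bond, and oxidation/reduction corrects C3 to 2,3-cis. C4 activation, galloylation and Lewis acid coupling with benzylated (+)-catechin, steered by the 3-O-galloyl group, install the 4β→8 bond.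

Key step: step 4

Assumption: 3,5-bis(benzyloxy)phenol and 3,4,5-tris(benzyloxy)benzoic acid are taken as purchasable, and IpcBH2 is used as a separately prepared stock reagent.

Step 1
Reactants: 1 3,5-bis(benzyloxy)phenol
Product: 2 1-(allyloxy)-3,5-bis(benzyloxy)benzene
Conditions: allyl bromide, K2CO3, acetone, reflux
Reagents that add atoms: allyl bromide C=CCBr
Why: Williamson ether synthesis; the only free phenol is alkylated by SN2 on the allylic bromide.

Step 2
Reactants: 2 1-(allyloxy)-3,5-bis(benzyloxy)benzene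
Product: 4 2-allyl-3,5-bis(benzyloxy)phenol, via ortho-dienone 3 (not isolated)
Conditions: N,N-diethylaniline, 195 °C
Reagents that add atoms: none
Why: Aromatic Claisen rearrangement; the two ortho positions are equivalent, so the [3,3] shift and tautomerisation of the dienone should give one regioisomer.

Step 3
Reactants: 4 2-allyl-3,5-bis(benzyloxy)phenol; 5 3,4,5-tris(benzyloxy)benzoic acid
Product: 6 2-allyl-3,5-bis(benzyloxy)phenyl 3,4,5-tris(benzyloxy)benzoate
Conditions: EDC·HCl, DMAP (cat.), CH2Cl2, rt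
Reagents that add atoms: none
Why: Steglich-type esterification of the phenol, which joins O1 to the future C2 and brings in the whole B ring.

Step 4
Reactants: 6 2-allyl-3,5-bis(benzyloxy)phenyl 3,4,5-tris(benzyloxy)benzoate
Product: 8 5,7-bis(benzyloxy)-2-[3,4,5-tris(benzyloxy)phenyl]-4H-chromene, via titanium alkylidene 7 (not isolated)
Conditions: TiCl4, TMEDA, Zn, PbCl2 (cat.), CH3CHBr2, THF/CH2Cl2, 0 to 65 °C
Reagents that add atoms: none
Why: The titanium ethylidene formed in situ first exchanges with the unhindered terminal alkene of 6 (propene leaves) to give alkylidene 7, whose Ti=C3 bond adds [2+2] across the ester C2=O; cycloreversion of the oxatitanacyclobutane expels a titanium oxo species and leaves the C2=C3 enol ether. The closest known reaction type is the olefinic ester cyclization (ring-closing carbonyl olefination with Takai–Utimoto-type alkylidenes) used for cyclic enol ethers and C-glycals. The pyran C ring is closed as a six-membered ring with the new double bond endocyclic, the four-atom tether C4–C4a–C8a–O1 holding alkylidene and carbonyl within reach. No stereocenter is created: 8 is achiral, so C2 and C3 can both be set in step 5 under reagent control. The step needs alkene exchange to outrun direct ethylidenation of the carbonyl, which the substituted ethylidene reagent, the conjugated benzoate-type carbonyl and the ortho-substituted aryloxy group all favour; 6 holds only one alkene and one ester, and benzyl ethers are inert to the reagent.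

Step 5
Reactants: 8 5,7-bis(benzyloxy)-2-[3,4,5-tris(benzyloxy)phenyl]-4H-chromene
Product: 10 (2R,3S)-5,7-bis(benzyloxy)-2-[3,4,5-tris(benzyloxy)phenyl]chroman-3-ol, via organoborane 9 (not isolated)
Conditions: IpcBH2 [from (+)-α-pinene], Et2O/THF, −25 to 0 °C; then NaOH, H2O2, 0 °C to rt
Reagents that add atoms: hydrogen peroxide OO
Why: Brown asymmetric hydroboration: boron goes to C3 (β to O1, away from the aryl group), H and B add syn to the β face chosen by the isopinocampheyl group as in 1-arylcycloalkenes (S carbinol centre), and oxidation with retention should give the 2,3-trans (2R,3S) alcohol.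

Step 6
Reactants: 10 (2R,3S)-5,7-bis(benzyloxy)-2-[3,4,5-tris(benzyloxy)phenyl]chroman-3-ol
Product: 11 (2R)-5,7-bis(benzyloxy)-2-[3,4,5-tris(benzyloxy)phenyl]chroman-3-one
Conditions: Dess–Martin periodinane, CH2Cl2, rt
Reagents that add atoms: none
Why: Dess–Martin oxidation under near-neutral conditions removes the C3 stereocenter while the enolisable C2 centre should keep its configuration.

Step 7
Reactants: 11 (2R)-5,7-bis(benzyloxy)-2-[3,4,5-tris(benzyloxy)phenyl]chroman-3-one
Product: 12 (2R,3R)-5,7-bis(benzyloxy)-2-[3,4,5-tris(benzyloxy)phenyl]chroman-3-ol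
Conditions: L-Selectride, THF, −78 °C
Reagents that add atoms: none
Why: Substrate-controlled ketone reduction: the bulky borohydride attacks C3 from the β face opposite the 2α-aryl group and should give the axial 3α-alcohol, that is the 2,3-cis (epi) series.

Step 8
Reactants: 12 (2R,3R)-5,7-bis(benzyloxy)-2-[3,4,5-tris(benzyloxy)phenyl]chroman-3-ol
Product: 13 (2R,3R,4S)-5,7-bis(benzyloxy)-4-(2-ethoxyethoxy)-2-[3,4,5-tris(benzyloxy)phenyl]chroman-3-ol
Conditions: DDQ, 2-ethoxyethanol, CH2Cl2, rt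
Reagents that add atoms: 2-ethoxyethanol CCOCCO
Why: DDQ oxidative benzylic etherification at C4, the C–H conjugated with the 5,7-dialkoxy A ring and O1, with the alcohol entering from the β face anti to the axial 3α-OH.

Step 9
Reactants: 13 (2R,3R,4S)-5,7-bis(benzyloxy)-4-(2-ethoxyethoxy)-2-[3,4,5-tris(benzyloxy)phenyl]chroman-3-ol; 5 3,4,5-tris(benzyloxy)benzoic acid
Product: 14 (2R,3R,4S)-5,7-bis(benzyloxy)-4-(2-ethoxyethoxy)-2-[3,4,5-tris(benzyloxy)phenyl]chroman-3-yl 3,4,5-tris(benzyloxy)benzoate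
Conditions: EDC·HCl, DMAP, CH2Cl2, rt
Reagents that add atoms: none
Why: Steglich-type esterification of the only free hydroxyl group; no stereocenter is touched.

Step 10
Reactants: 15 (+)-catechin
Product: 16 (2R,3S)-5,7-bis(benzyloxy)-2-[3,4-bis(benzyloxy)phenyl]chroman-3-ol
Conditions: BnBr, K2CO3, DMF, 0 °C to rt
Reagents that add atoms: benzyl bromide BrCc1ccccc1
Why: Williamson ether synthesis; carbonate deprotonates only the four phenols, so the aliphatic 3-OH stays free.

Step 11
Reactants: 14 (2R,3R,4S)-5,7-bis(benzyloxy)-4-(2-ethoxyethoxy)-2-[3,4,5-tris(benzyloxy)phenyl]chroman-3-yl 3,4,5-tris(benzyloxy)benzoate; 16 (2R,3S)-5,7-bis(benzyloxy)-2-[3,4-bis(benzyloxy)phenyl]chroman-3-ol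
Product: 18 dodeca-O-benzyl-3-O-galloyl-(−)-epigallocatechin-(4β→8)-(+)-catechin, via flavan-4-yl cation 17 (not isolated)
Conditions: TMSOTf (cat.), 16 in excess, CH2Cl2, −78 °C
Reagents that add atoms: none
Why: Lewis acid-catalysed Friedel–Crafts alkylation: ionisation of the C4 ether gives cation 17, whose α face is covered by the neighbouring 3α-O-galloyl group, so the most nucleophilic carbon of 16 (C8) should attack from the β face and set C4 as 3,4-trans (4R).

Step 12
Reactants: 18 dodeca-O-benzyl-3-O-galloyl-(−)-epigallocatechin-(4β→8)-(+)-catechin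
Product: 19 3-O-galloyl-(−)-epigallocatechin-(4β→8)-(+)-catechin (CNP0129434.1)
Conditions: H2 (1 atm), Pd(OH)2/C, THF/MeOH/H2O, rt
Reagents that add atoms: none
Why: Catalytic hydrogenolysis of the twelve benzyl ethers under neutral conditions, which leaves the gallate ester, the interflavan bond and all five stereocenters untouched.

Compound list
1 | 3,5-bis(benzyloxy)phenol | Oc1cc(OCc2ccccc2)cc(OCc2ccccc2)c1 | starting material
2 | 1-(allyloxy)-3,5-bis(benzyloxy)benzene | C=CCOc1cc(OCc2ccccc2)cc(OCc2ccccc2)c1 | intermediate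
3 | 6-allyl-3,5-bis(benzyloxy)cyclohexa-2,4-dien-1-one (ortho-dienone, not isolated) | C=CCC1C(=O)C=C(OCc2ccccc2)C=C1OCc1ccccc1 | intermediate
4 | 2-allyl-3,5-bis(benzyloxy)phenol | C=CCc1c(O)cc(OCc2ccccc2)cc1OCc1ccccc1 | intermediate
5 | 3,4,5-tris(benzyloxy)benzoic acid | O=C(O)c1cc(OCc2ccccc2)c(OCc2ccccc2)c(OCc2ccccc2)c1 | starting material
6 | 2-allyl-3,5-bis(benzyloxy)phenyl 3,4,5-tris(benzyloxy)benzoate | C=CCc1c(OC(=O)c2cc(OCc3ccccc3)c(OCc3ccccc3)c(OCc3ccccc3)c2)cc(OCc2ccccc2)cc1OCc1ccccc1 | intermediate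
7 | titanium alkylidene at C3 (ligand sphere simplified to two chlorides, not isolated) | Cl[Ti](Cl)=CCc1c(OC(=O)c2cc(OCc3ccccc3)c(OCc3ccccc3)c(OCc3ccccc3)c2)cc(OCc2ccccc2)cc1OCc1ccccc1 | intermediate
8 | 5,7-bis(benzyloxy)-2-[3,4,5-tris(benzyloxy)phenyl]-4H-chromene (penta-O-benzyl flav-2-ene) | C1=C(c2cc(OCc3ccccc3)c(OCc3ccccc3)c(OCc3ccccc3)c2)Oc2cc(OCc3ccccc3)cc(OCc3ccccc3)c2C1 | intermediate
9 | (isopinocampheyl)[(2S,3S)-flavan-3-yl]borane (not isolated) | C[C@H]1[C@H](B[C@H]2Cc3c(OCc4ccccc4)cc(OCc4ccccc4)cc3O[C@@H]2c2cc(OCc3ccccc3)c(OCc3ccccc3)c(OCc3ccccc3)c2)C[C@@H]2C[C@H]1C2(C)C | intermediate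
10 | (2R,3S)-5,7-bis(benzyloxy)-2-[3,4,5-tris(benzyloxy)phenyl]chroman-3-ol (penta-O-benzyl-(+)-gallocatechin) | O[C@H]1Cc2c(OCc3ccccc3)cc(OCc3ccccc3)cc2O[C@@H]1c1cc(OCc2ccccc2)c(OCc2ccccc2)c(OCc2ccccc2)c1 | intermediate
11 | (2R)-5,7-bis(benzyloxy)-2-[3,4,5-tris(benzyloxy)phenyl]chroman-3-one | O=C1Cc2c(OCc3ccccc3)cc(OCc3ccccc3)cc2O[C@@H]1c1cc(OCc2ccccc2)c(OCc2ccccc2)c(OCc2ccccc2)c1 | intermediate
12 | (2R,3R)-5,7-bis(benzyloxy)-2-[3,4,5-tris(benzyloxy)phenyl]chroman-3-ol (penta-O-benzyl-(−)-epigallocatechin) | O[C@@H]1Cc2c(OCc3ccccc3)cc(OCc3ccccc3)cc2O[C@@H]1c1cc(OCc2ccccc2)c(OCc2ccccc2)c(OCc2ccccc2)c1 | intermediate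
13 | (2R,3R,4S)-5,7-bis(benzyloxy)-4-(2-ethoxyethoxy)-2-[3,4,5-tris(benzyloxy)phenyl]chroman-3-ol (4β ether) | O[C@@H]1[C@@H](OCCOCC)c2c(OCc3ccccc3)cc(OCc3ccccc3)cc2O[C@@H]1c1cc(OCc2ccccc2)c(OCc2ccccc2)c(OCc2ccccc2)c1 | intermediate
14 | (2R,3R,4S)-5,7-bis(benzyloxy)-4-(2-ethoxyethoxy)-2-[3,4,5-tris(benzyloxy)phenyl]chroman-3-yl 3,4,5-tris(benzyloxy)benzoate | O=C(O[C@@H]1[C@@H](OCCOCC)c2c(OCc3ccccc3)cc(OCc3ccccc3)cc2O[C@@H]1c1cc(OCc2ccccc2)c(OCc2ccccc2)c(OCc2ccccc2)c1)c1cc(OCc2ccccc2)c(OCc2ccccc2)c(OCc2ccccc2)c1 | intermediate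
15 | (+)-catechin, (2R,3S) | O[C@H]1Cc2c(O)cc(O)cc2O[C@@H]1c1ccc(O)c(O)c1 | starting material
16 | (2R,3S)-5,7-bis(benzyloxy)-2-[3,4-bis(benzyloxy)phenyl]chroman-3-ol (tetra-O-benzyl-(+)-catechin) | O[C@H]1Cc2c(OCc3ccccc3)cc(OCc3ccccc3)cc2O[C@@H]1c1ccc(OCc2ccccc2)c(OCc2ccccc2)c1 | intermediate
17 | (2R,3R)-3-galloyloxyflavan-4-yl cation, octa-O-benzyl (not isolated) | O=C(O[C@@H]1[CH+]c2c(OCc3ccccc3)cc(OCc3ccccc3)cc2O[C@@H]1c1cc(OCc2ccccc2)c(OCc2ccccc2)c(OCc2ccccc2)c1)c1cc(OCc2ccccc2)c(OCc2ccccc2)c(OCc2ccccc2)c1 | intermediate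
18 | dodeca-O-benzyl-3-O-galloyl-(−)-epigallocatechin-(4β→8)-(+)-catechin (upper 2R,3R,4R; lower 2R,3S) | O=C(O[C@@H]1[C@@H](c2c(OCc3ccccc3)cc(OCc3ccccc3)c3c2O[C@H](c2ccc(OCc4ccccc4)c(OCc4ccccc4)c2)[C@@H](O)C3)c2c(OCc3ccccc3)cc(OCc3ccccc3)cc2O[C@@H]1c1cc(OCc2ccccc2)c(OCc2ccccc2)c(OCc2ccccc2)c1)c1cc(OCc2ccccc2)c(OCc2ccccc2)c(OCc2ccccc2)c1 | intermediate
19 | 3-O-galloyl-(−)-epigallocatechin-(4β→8)-(+)-catechin (CNP0129434.1) | O=C(O[C@@H]1[C@@H](c2c(O)cc(O)c3c2O[C@H](c2ccc(O)c(O)c2)[C@@H](O)C3)c2c(O)cc(O)cc2O[C@@H]1c1cc(O)c(O)c(O)c1)c1cc(O)c(O)c(O)c1 | target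

Total step count: 12. Longest linear sequence: 11 (steps 1–9, 11, 12).

Steps most likely to fail

Step 4. The ethylidene reagent may olefinate the ester carbonyl directly before it has exchanged with the allyl group, or the low-valent metal may cleave the aryl ester reductively. Either would stop the ring closure. The fallback separates the two events. It sets out from 6: a Petasis methylenation (Cp2TiMe2, toluene, 80 °C) would give the acyclic enol ether 2-allyl-3,5-bis(benzyloxy)phenyl 1-[3,4,5-tris(benzyloxy)phenyl]vinyl ether F1. A ruthenium-catalysed ring-closing metathesis (second-generation Grubbs catalyst, 1,4-benzoquinone against allyl isomerisation, toluene, 80 °C) would then form the same C2=C3 bond and return to 8.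

Step 5. Facial selectivity on this large enol ether may be poor, or the β-aryloxyborane may lose the A-ring phenoxide by elimination before oxidation. The fallback moves the stereochemical decision from the alkene to the ketone and sets out from 8.
- Achiral hydroboration (BH3·SMe2, then NaBO3) would give 10 together with its enantiomer, the (2S,3R)-alcohol F2.
- Dess–Martin oxidation would give 11 together with the (2S)-ketone F3.
- C2 of the ketone epimerises readily under base. A Noyori–Ikariya transfer hydrogenation under dynamic kinetic resolution (Ru–TsDPEN, HCO2H/Et3N), using the catalyst antipode that delivers hydride to the Si face of C3 of the 2R ketone, would funnel both ketones into the cis alcohol and return to 12.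

Step 11. The electrophile may attack another molecule of itself or the first-formed dimer (oligomerisation), or the nucleophile may react through C6. The fallback caps the competing nucleophilic site and sets out from 14.
- Bromination of C8 of the upper A ring (NBS, CH2Cl2, −78 to 0 °C) would give the 8-bromo electrophile F4, which can no longer act as a nucleophile.
- Its TMSOTf-promoted coupling with 16 would give the 8-bromo dimer F5.
- Hydrogenolysis (H2, Pd(OH)2/C, Et3N) would remove the bromine together with the benzyl groups and return to 19.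

Further compounds
F1 | step 4 | 2-allyl-3,5-bis(benzyloxy)phenyl 1-[3,4,5-tris(benzyloxy)phenyl]vinyl ether | C=CCc1c(OC(=C)c2cc(OCc3ccccc3)c(OCc3ccccc3)c(OCc3ccccc3)c2)cc(OCc2ccccc2)cc1OCc1ccccc1
F2 | step 5 | (2S,3R)-5,7-bis(benzyloxy)-2-[3,4,5-tris(benzyloxy)phenyl]chroman-3-ol (enantiomer of 10) | O[C@@H]1Cc2c(OCc3ccccc3)cc(OCc3ccccc3)cc2O[C@H]1c1cc(OCc2ccccc2)c(OCc2ccccc2)c(OCc2ccccc2)c1
F3 | step 5 | (2S)-5,7-bis(benzyloxy)-2-[3,4,5-tris(benzyloxy)phenyl]chroman-3-one (enantiomer of 11) | O=C1Cc2c(OCc3ccccc3)cc(OCc3ccccc3)cc2O[C@H]1c1cc(OCc2ccccc2)c(OCc2ccccc2)c(OCc2ccccc2)c1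
F4 | step 11 | 8-bromo derivative of 14 | O=C(O[C@@H]1[C@@H](OCCOCC)c2c(OCc3ccccc3)cc(OCc3ccccc3)c(Br)c2O[C@@H]1c1cc(OCc2ccccc2)c(OCc2ccccc2)c(OCc2ccccc2)c1)c1cc(OCc2ccccc2)c(OCc2ccccc2)c(OCc2ccccc2)c1
F5 | step 11 | 8-bromo derivative of 18 (bromine on the upper A ring) | O=C(O[C@@H]1[C@@H](c2c(OCc3ccccc3)cc(OCc3ccccc3)c3c2O[C@H](c2ccc(OCc4ccccc4)c(OCc4ccccc4)c2)[C@@H](O)C3)c2c(OCc3ccccc3)cc(OCc3ccccc3)c(Br)c2O[C@@H]1c1cc(OCc2ccccc2)c(OCc2ccccc2)c(OCc2ccccc2)c1)c1cc(OCc2ccccc2)c(OCc2ccccc2)c(OCc2ccccc2)c1
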